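**Plan**

- Ring A carries oxygen on positions 1, 3 and 5, hydrogen on positions 2 and 6, and its fourth oxygen (the ether to ring B) on position 4, so it is a folded triketide with an aryloxy group on its central carbon. The retrosynthesis opens the bond between positions 1 and 6 of ring A (Claisen) to a 4-aryloxy-3,5-dioxohexanoate; the ether bond at position 4 goes back to SN2 on 3-chloropentane-2,4-dione and the ester carbon to dimethyl carbonate.
- The five other ether bonds (from each bridging oxygen to position 1 of rings C, D, E, F and G) are cut from the ring G end. Each is an SNAr of a phenoxide on a fluorobenzaldehyde, whose formyl-bearing carbon afterwards becomes the next phenol carbon (Baeyer–Villiger). The last cut is sixteen O–CH3 bonds.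
- Forward: ring B comes from syringaldehyde, ring A is cyclised onto it, the triol is methylated and the benzyl group removed. Rings C, D, E, F and G are then joined in that order, and all methyl ethers are cleaved at the end.
- Stereochemistry: the target has no stereocentre. The only one on the way, carbon 4 of the open-chain keto ester, is racemic and enolisable and ends as the aromatic carbon at position 4 of ring A.

Key step: step 5

**Remarks on the chemistry**

- Rings are lettered A to G along the chain. In ring A the ether oxygen to ring B is on position 4 and the hydroxyls are on positions 1, 3 and 5. In rings B, C, E, F and G the ether oxygen on the ring A side sits on position 1 and the next oxygen on position 4, flanked by oxygens on positions 3 and 5. In ring D the oxygen from ring C is on position 1, the oxygen to ring E on position 2, and positions 3, 4 and 5 carry oxygen.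
- The hexanoate chain of the keto ester is numbered from the ester carbon (carbon 1) to the terminal methyl carbon (carbon 6).
- "Ring A–C aldehyde" and the like mean the chain from ring A to the second-named ring with every ring oxygen methylated and a formyl group on the carbon of the last ring that later carries the next oxygen (position 4, or position 2 in ring D). The corresponding "formate" and "phenol" carry OCHO or OH on that carbon.
- 5-Fluoro-1,2,3-trimethoxybenzene is made in step 10 from the aniline and is not assumed to be purchasable.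
- Free polyphenols (10, 33) and 2,6-dimethoxyphenols are handled under argon.

**Route**

Step 1
Reactants: 1 syringaldehyde (4-hydroxy-3,5-dimethoxybenzaldehyde)
Product: 2 4-(benzyloxy)-3,5-dimethoxybenzaldehyde
Conditions: BnBr, K2CO3, DMF, 60 °C
Reagents that add atoms: benzyl bromide, BrCc1ccccc1
Why: Williamson ether synthesis on a phenol made acidic by the para formyl group should benzylate the only hydroxyl cleanly.

Step 2
Reactants: 2 4-(benzyloxy)-3,5-dimethoxybenzaldehyde
Product: 4 4-(benzyloxy)-3,5-dimethoxyphenol, via ring B formate 3 (not isolated)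
Conditions: mCPBA, CH2Cl2, 0 °C to rt; then MeOH, cat. HCl, rt
Reagents that add atoms: mCPBA (3-chloroperoxybenzoic acid), OOC(=O)c1cccc(Cl)c1
Why: Baeyer–Villiger (Dakin-type) oxidation, in which the electron-rich aryl group migrates in the Criegee adduct to give formate 3, which acidic methanol cleaves to the phenol.

Step 3
Reactants: 4 4-(benzyloxy)-3,5-dimethoxyphenol; 5 3-chloropentane-2,4-dione
Product: 6 3-[4-(benzyloxy)-3,5-dimethoxyphenoxy]pentane-2,4-dione
Conditions: Cs2CO3, acetone, reflux
Reagents that add atoms: none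
Why: Williamson-type SN2 displacement of chloride from the carbon between the two carbonyls by the unhindered phenoxide of 4 is an established way to 3-aryloxypentane-2,4-diones, and it makes the future ether bond at position 4 of ring A at an sp3 carbon instead of by aryl ether coupling at a position flanked by two oxygens.

Step 4
Reactants: 6 3-[4-(benzyloxy)-3,5-dimethoxyphenoxy]pentane-2,4-dione; 7 dimethyl carbonate
Product: 8 methyl 4-[4-(benzyloxy)-3,5-dimethoxyphenoxy]-3,5-dioxohexanoate (racemic, keto–enol mixture)
Conditions: LiN(iPr)2 (3.3 equiv), THF, −78 to 0 °C; 7 (1.3 equiv), −78 °C to rt; aq. NH4Cl, 0 °C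
Reagents that add atoms: none
Why: Harris-type 1,3-diketone dianion chemistry, in which the second deprotonation takes a terminal methyl hydrogen and the resulting primary carbanion is acylated by dimethyl carbonate (Claisen-type carboxylation), the third equivalent of base taking up the more acidic product.

Step 5
Reactants: 8 methyl 4-[4-(benzyloxy)-3,5-dimethoxyphenoxy]-3,5-dioxohexanoate
Product: 10 2-[4-(benzyloxy)-3,5-dimethoxyphenoxy]benzene-1,3,5-triol, via cyclohexane-1,3,5-trione 9 (not isolated)
Conditions: NaOMe (5 equiv), diglyme (0.05 M), 140 °C, argon; then cold 2 M HCl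
Reagents that add atoms: none
Why: Methoxide deprotonates 8 at carbons 2 and 4 of the chain and, reversibly at this temperature, at the methyl carbon 6; the carbanion at carbon 6 (enolate of the ketone at carbon 5) adds to the ester carbonyl (carbon 1) and methoxide leaves, which joins the carbons that become positions 1 and 6 of ring A and gives trione 9. This is a Claisen (Dieckmann-type) condensation, the laboratory counterpart of triketide folding, of the kind by which 3,5-dioxohexanoate esters are converted into phloroglucinol under strongly basic conditions. Ring A closes in a 6-(enolendo)-exo-trig mode, the only carbocyclic closure open to the chain, since every aldol alternative would give a four-membered ring. No stereocentre is formed, and the single stereogenic carbon of 8 (carbon 4 of the chain) becomes the aromatic carbon at position 4 of ring A. The selectivity required is carbon over oxygen acylation, because the enolate oxygen on carbon 5 can close a 4-hydroxy-2-pyranone instead; with methoxide present that lactone should reopen to the ester, whereas 9 tautomerises to the aromatic phloroglucinolate and does not return, so the equilibria should drain toward 10. The aryloxy group stays in place because it sits on an enolate carbon throughout, and the cold acidic quench avoids acid-induced benzofuran closure of any unreacted 8.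

Step 6
Reactants: 10 2-[4-(benzyloxy)-3,5-dimethoxyphenoxy]benzene-1,3,5-triol
Product: 11 2-[4-(benzyloxy)-3,5-dimethoxyphenoxy]-1,3,5-trimethoxybenzene
Conditions: Me2SO4 (4 equiv), K2CO3, acetone, reflux, argon
Reagents that add atoms: dimethyl sulfate, COS(=O)(=O)OC
Why: Williamson O-methylation with dimethyl sulfate and K2CO3 in acetone is the standard conversion of phloroglucinols into trimethyl ethers and should keep methylation at ring carbon low because the hard electrophile favours oxygen.

Step 7
Reactants: 11 2-[4-(benzyloxy)-3,5-dimethoxyphenoxy]-1,3,5-trimethoxybenzene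
Product: 12 2,6-dimethoxy-4-(2,4,6-trimethoxyphenoxy)phenol (ring A–B phenol)
Conditions: H2 (1 atm), Pd/C (10%), EtOAc–MeOH, rt
Reagents that add atoms: none
Why: Catalytic hydrogenolysis cleaves only the benzylic C–O bond and leaves methyl and diaryl ethers untouched, which frees the hydroxyl on position 4 of ring B as the single nucleophilic site.

Step 8
Reactants: 12 2,6-dimethoxy-4-(2,4,6-trimethoxyphenoxy)phenol; 13 4-fluoro-2,6-dimethoxybenzaldehyde
Product: 14 2,6-dimethoxy-4-[2,6-dimethoxy-4-(2,4,6-trimethoxyphenoxy)phenoxy]benzaldehyde (ring A–C aldehyde)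
Conditions: K2CO3, DMF, 120 °C
Reagents that add atoms: none
Why: Nucleophilic aromatic substitution by addition–elimination, in which the formyl group para to fluorine stabilises the Meisenheimer intermediate, the two methoxy groups are meta to the reacting carbon and do not oppose it, and the 2,6-dimethoxyphenoxide of 12 is hindered but strongly nucleophilic.

Step 9
Reactants: 14 ring A–C aldehyde
Product: 16 2,6-dimethoxy-4-[2,6-dimethoxy-4-(2,4,6-trimethoxyphenoxy)phenoxy]phenol (ring A–C phenol), via ring A–C formate 15 (not isolated)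
Conditions: mCPBA (1.3 equiv), CH2Cl2, 0 °C to rt; then MeOH, cat. HCl, rt
Reagents that add atoms: mCPBA (3-chloroperoxybenzoic acid), OOC(=O)c1cccc(Cl)c1
Why: Baeyer–Villiger (Dakin-type) oxidation, in which the ring C carbon flanked by two methoxy groups migrates in preference to hydrogen, and the formate keeps the new electron-rich phenol masked until the peracid is consumed.

Step 10
Reactants: 17 3,4,5-trimethoxyaniline
Product: 19 5-fluoro-1,2,3-trimethoxybenzene, via diazonium fluoride 18 (not isolated)
Conditions: NaNO2, HF·pyridine (70%), 0 °C; then 80 °C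
Reagents that add atoms: hydrogen fluoride (as HF·pyridine), F
Why: Fluorodediazoniation of Balz–Schiemann type run in one pot, in which diazotisation gives 18, warming expels dinitrogen and the aryl cation is captured by fluoride.

Step 11
Reactants: 19 5-fluoro-1,2,3-trimethoxybenzene
Product: 20 6-fluoro-2,3,4-trimethoxybenzaldehyde
Conditions: Cl2CHOMe, TiCl4, CH2Cl2, −10 to 0 °C; ice water
Reagents that add atoms: dichloromethyl methyl ether, COC(Cl)Cl; water, O
Why: Rieche formylation (Friedel–Crafts type), in which the two free ring positions are equivalent by symmetry and each is ortho and para to methoxy groups, so a single aldehyde with the formyl group next to fluorine is expected.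

Step 12
Reactants: 16 ring A–C phenol; 20 6-fluoro-2,3,4-trimethoxybenzaldehyde
Product: 21 ring A–D aldehyde (6-aryloxy-2,3,4-trimethoxybenzaldehyde whose aryloxy group is 16 bonded through its phenol oxygen)
Conditions: Cs2CO3, DMSO, 110 °C
Reagents that add atoms: none
Why: SNAr activated by the ortho formyl group, in which the donation of the para methoxy group is offset by the two meta methoxy groups and Cs2CO3 in DMSO supplies a weakly paired phenoxide for this less activated fluoride.

Step 13
Reactants: 21 ring A–D aldehyde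
Product: 23 ring A–D phenol (21 carrying OH in place of CHO on position 2 of ring D), via ring A–D formate 22 (not isolated)
Conditions: mCPBA (1.3 equiv), CH2Cl2, 0 °C to rt; then MeOH, cat. HCl, rt
Reagents that add atoms: mCPBA (3-chloroperoxybenzoic acid), OOC(=O)c1cccc(Cl)c1
Why: Baeyer–Villiger (Dakin-type) oxidation, favoured here because the migrating carbon (position 2 of ring D) has an aryloxy and a methoxy group ortho and a further methoxy group para.

Step 14
Reactants: 23 ring A–D phenol; 13 4-fluoro-2,6-dimethoxybenzaldehyde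
Product: 24 ring A–E aldehyde (2,6-dimethoxy-4-aryloxybenzaldehyde whose aryloxy group is 23 bonded through its phenol oxygen)
Conditions: Cs2CO3, DMSO, 110 °C
Reagents that add atoms: none
Why: SNAr as in step 8, in which the phenoxide on position 2 of ring D, flanked by an aryloxy and a methoxy group, attacks an unhindered C–F carbon and ring C cannot take part in a Smiles-type aryl transfer because it carries no electron-withdrawing group.

Step 15
Reactants: 24 ring A–E aldehyde
Product: 26 ring A–E phenol (24 carrying OH in place of CHO on position 4 of ring E), via ring A–E formate 25 (not isolated)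
Conditions: mCPBA (1.3 equiv), CH2Cl2, 0 °C to rt; then MeOH, cat. HCl, rt
Reagents that add atoms: mCPBA (3-chloroperoxybenzoic acid), OOC(=O)c1cccc(Cl)c1
Why: Baeyer–Villiger (Dakin-type) oxidation of a 2,6-dimethoxy-4-aryloxybenzaldehyde, the same substrate type as in step 9.

Step 16
Reactants: 26 ring A–E phenol; 13 4-fluoro-2,6-dimethoxybenzaldehyde
Product: 27 ring A–F aldehyde (2,6-dimethoxy-4-aryloxybenzaldehyde whose aryloxy group is 26 bonded through its phenol oxygen)
Conditions: K2CO3, DMF, 120 °C
Reagents that add atoms: none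
Why: SNAr of a 2,6-dimethoxyphenoxide on the para-formyl-activated fluoride, the same pairing as in step 8.

Step 17
Reactants: 27 ring A–F aldehyde
Product: 29 ring A–F phenol (27 carrying OH in place of CHO on position 4 of ring F), via ring A–F formate 28 (not isolated)
Conditions: mCPBA (1.3 equiv), CH2Cl2, 0 °C to rt; then MeOH, cat. HCl, rt
Reagents that add atoms: mCPBA (3-chloroperoxybenzoic acid), OOC(=O)c1cccc(Cl)c1
Why: Baeyer–Villiger (Dakin-type) oxidation, as in step 9.

Step 18
Reactants: 29 ring A–F phenol; 13 4-fluoro-2,6-dimethoxybenzaldehyde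
Product: 30 ring A–G aldehyde (2,6-dimethoxy-4-aryloxybenzaldehyde whose aryloxy group is 29 bonded through its phenol oxygen)
Conditions: K2CO3, DMF, 120 °C
Reagents that add atoms: none
Why: SNAr as in step 8, which brings in ring G with the oxygens on its positions 3 and 5 in place and a formyl group marking its position 4.

Step 19
Reactants: 30 ring A–G aldehyde
Product: 32 ring A–G phenol (30 carrying OH in place of CHO on position 4 of ring G; sixteen methyl ethers), via ring A–G formate 31 (not isolated)
Conditions: mCPBA (1.3 equiv), CH2Cl2, 0 °C to rt; then MeOH, cat. HCl, rt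
Reagents that add atoms: mCPBA (3-chloroperoxybenzoic acid), OOC(=O)c1cccc(Cl)c1
Why: Baeyer–Villiger (Dakin-type) oxidation installs the last oxygen (position 4 of ring G), which can stay free because only deprotection follows.

Step 20
Reactants: 32 ring A–G phenol
Product: 33 CNP0304148.0
Conditions: BBr3 (about 2 equiv per OMe), CH2Cl2, −78 °C to rt, argon; MeOH then H2O; Sephadex LH-20 (MeOH)
Reagents that add atoms: none
Why: Lewis acid-mediated aryl methyl ether cleavage, in which each methoxy oxygen binds boron and bromide attacks the methyl carbon by SN2, a path closed to the diaryl ether bonds, so only the sixteen O–CH3 bonds should break and aqueous work-up releases the free polyphenol.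

**Compound list**

1 | syringaldehyde (4-hydroxy-3,5-dimethoxybenzaldehyde) | COc1cc(C=O)cc(OC)c1O | starting material
2 | 4-(benzyloxy)-3,5-dimethoxybenzaldehyde | COc1cc(C=O)cc(OC)c1OCc1ccccc1 | intermediate
3 | 4-(benzyloxy)-3,5-dimethoxyphenyl formate | COc1cc(OC=O)cc(OC)c1OCc1ccccc1 | intermediate
4 | 4-(benzyloxy)-3,5-dimethoxyphenol | COc1cc(O)cc(OC)c1OCc1ccccc1 | intermediate
5 | 3-chloropentane-2,4-dione | CC(=O)C(Cl)C(C)=O | starting material
6 | 3-[4-(benzyloxy)-3,5-dimethoxyphenoxy]pentane-2,4-dione | CC(=O)C(Oc1cc(OC)c(OCc2ccccc2)c(OC)c1)C(C)=O | intermediate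
7 | dimethyl carbonate | COC(=O)OC | starting material
8 | methyl 4-[4-(benzyloxy)-3,5-dimethoxyphenoxy]-3,5-dioxohexanoate (racemic) | COC(=O)CC(=O)C(Oc1cc(OC)c(OCc2ccccc2)c(OC)c1)C(C)=O | intermediate
9 | 2-[4-(benzyloxy)-3,5-dimethoxyphenoxy]cyclohexane-1,3,5-trione | O=C1CC(=O)C(Oc2cc(OC)c(OCc3ccccc3)c(OC)c2)C(=O)C1 | intermediate
10 | 2-[4-(benzyloxy)-3,5-dimethoxyphenoxy]benzene-1,3,5-triol | Oc1cc(O)c(Oc2cc(OC)c(OCc3ccccc3)c(OC)c2)c(O)c1 | intermediate
11 | 2-[4-(benzyloxy)-3,5-dimethoxyphenoxy]-1,3,5-trimethoxybenzene | COc1cc(OC)c(Oc2cc(OC)c(OCc3ccccc3)c(OC)c2)c(OC)c1 | intermediate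
12 | 2,6-dimethoxy-4-(2,4,6-trimethoxyphenoxy)phenol | COc1cc(OC)c(Oc2cc(OC)c(O)c(OC)c2)c(OC)c1 | intermediate
13 | 4-fluoro-2,6-dimethoxybenzaldehyde | COc1cc(F)cc(OC)c1C=O | starting material
14 | 2,6-dimethoxy-4-[2,6-dimethoxy-4-(2,4,6-trimethoxyphenoxy)phenoxy]benzaldehyde | COc1cc(OC)c(Oc2cc(OC)c(Oc3cc(OC)c(C=O)c(OC)c3)c(OC)c2)c(OC)c1 | intermediate
15 | 2,6-dimethoxy-4-[2,6-dimethoxy-4-(2,4,6-trimethoxyphenoxy)phenoxy]phenyl formate | COc1cc(OC)c(Oc2cc(OC)c(Oc3cc(OC)c(OC=O)c(OC)c3)c(OC)c2)c(OC)c1 | intermediate
16 | 2,6-dimethoxy-4-[2,6-dimethoxy-4-(2,4,6-trimethoxyphenoxy)phenoxy]phenol | COc1cc(OC)c(Oc2cc(OC)c(Oc3cc(OC)c(O)c(OC)c3)c(OC)c2)c(OC)c1 | intermediate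
17 | 3,4,5-trimethoxyaniline | COc1cc(N)cc(OC)c1OC | starting material
18 | 3,4,5-trimethoxybenzenediazonium fluoride | COc1cc([N+]#N)cc(OC)c1OC.[F-] | intermediate
19 | 5-fluoro-1,2,3-trimethoxybenzene | COc1cc(F)cc(OC)c1OC | intermediate
20 | 6-fluoro-2,3,4-trimethoxybenzaldehyde | COc1cc(F)c(C=O)c(OC)c1OC | intermediate
21 | 6-{2,6-dimethoxy-4-[2,6-dimethoxy-4-(2,4,6-trimethoxyphenoxy)phenoxy]phenoxy}-2,3,4-trimethoxybenzaldehyde (ring A–D aldehyde) | COc1cc(OC)c(Oc2cc(OC)c(Oc3cc(OC)c(Oc4cc(OC)c(OC)c(OC)c4C=O)c(OC)c3)c(OC)c2)c(OC)c1 | intermediate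
22 | 6-{2,6-dimethoxy-4-[2,6-dimethoxy-4-(2,4,6-trimethoxyphenoxy)phenoxy]phenoxy}-2,3,4-trimethoxyphenyl formate (ring A–D formate) | COc1cc(OC)c(Oc2cc(OC)c(Oc3cc(OC)c(Oc4cc(OC)c(OC)c(OC)c4OC=O)c(OC)c3)c(OC)c2)c(OC)c1 | intermediate
23 | 6-{2,6-dimethoxy-4-[2,6-dimethoxy-4-(2,4,6-trimethoxyphenoxy)phenoxy]phenoxy}-2,3,4-trimethoxyphenol (ring A–D phenol) | COc1cc(OC)c(Oc2cc(OC)c(Oc3cc(OC)c(Oc4cc(OC)c(OC)c(OC)c4O)c(OC)c3)c(OC)c2)c(OC)c1 | intermediate
24 | ring A–E aldehyde: 2,6-dimethoxybenzaldehyde carrying on its ring carbon 4 the aryloxy group of 23 | COc1cc(OC)c(Oc2cc(OC)c(Oc3cc(OC)c(Oc4cc(OC)c(OC)c(OC)c4Oc4cc(OC)c(C=O)c(OC)c4)c(OC)c3)c(OC)c2)c(OC)c1 | intermediate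
25 | ring A–E formate: 24 with OCHO in place of CHO | COc1cc(OC)c(Oc2cc(OC)c(Oc3cc(OC)c(Oc4cc(OC)c(OC)c(OC)c4Oc4cc(OC)c(OC=O)c(OC)c4)c(OC)c3)c(OC)c2)c(OC)c1 | intermediate
26 | ring A–E phenol: 24 with OH in place of CHO | COc1cc(OC)c(Oc2cc(OC)c(Oc3cc(OC)c(Oc4cc(OC)c(OC)c(OC)c4Oc4cc(OC)c(O)c(OC)c4)c(OC)c3)c(OC)c2)c(OC)c1 | intermediate
27 | ring A–F aldehyde: 2,6-dimethoxybenzaldehyde carrying on its ring carbon 4 the aryloxy group of 26 | COc1cc(OC)c(Oc2cc(OC)c(Oc3cc(OC)c(Oc4cc(OC)c(OC)c(OC)c4Oc4cc(OC)c(Oc5cc(OC)c(C=O)c(OC)c5)c(OC)c4)c(OC)c3)c(OC)c2)c(OC)c1 | intermediate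
28 | ring A–F formate: 27 with OCHO in place of CHO | COc1cc(OC)c(Oc2cc(OC)c(Oc3cc(OC)c(Oc4cc(OC)c(OC)c(OC)c4Oc4cc(OC)c(Oc5cc(OC)c(OC=O)c(OC)c5)c(OC)c4)c(OC)c3)c(OC)c2)c(OC)c1 | intermediate
29 | ring A–F phenol: 27 with OH in place of CHO | COc1cc(OC)c(Oc2cc(OC)c(Oc3cc(OC)c(Oc4cc(OC)c(OC)c(OC)c4Oc4cc(OC)c(Oc5cc(OC)c(O)c(OC)c5)c(OC)c4)c(OC)c3)c(OC)c2)c(OC)c1 | intermediate
30 | ring A–G aldehyde: 2,6-dimethoxybenzaldehyde carrying on its ring carbon 4 the aryloxy group of 29 | COc1cc(OC)c(Oc2cc(OC)c(Oc3cc(OC)c(Oc4cc(OC)c(OC)c(OC)c4Oc4cc(OC)c(Oc5cc(OC)c(Oc6cc(OC)c(C=O)c(OC)c6)c(OC)c5)c(OC)c4)c(OC)c3)c(OC)c2)c(OC)c1 | intermediate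
31 | ring A–G formate: 30 with OCHO in place of CHO | COc1cc(OC)c(Oc2cc(OC)c(Oc3cc(OC)c(Oc4cc(OC)c(OC)c(OC)c4Oc4cc(OC)c(Oc5cc(OC)c(Oc6cc(OC)c(OC=O)c(OC)c6)c(OC)c5)c(OC)c4)c(OC)c3)c(OC)c2)c(OC)c1 | intermediate
32 | ring A–G phenol: 30 with OH in place of CHO (hexadecamethyl ether of the target, hydroxyl on position 4 of ring G free) | COc1cc(OC)c(Oc2cc(OC)c(Oc3cc(OC)c(Oc4cc(OC)c(OC)c(OC)c4Oc4cc(OC)c(Oc5cc(OC)c(Oc6cc(OC)c(O)c(OC)c6)c(OC)c5)c(OC)c4)c(OC)c3)c(OC)c2)c(OC)c1 | intermediate
33 | CNP0304148.0, 5-{2,6-dihydroxy-4-[2,6-dihydroxy-4-(2,4,6-trihydroxyphenoxy)phenoxy]phenoxy}-4-{3,5-dihydroxy-4-[3,5-dihydroxy-4-(3,4,5-trihydroxyphenoxy)phenoxy]phenoxy}benzene-1,2,3-triol | Oc1cc(O)c(Oc2cc(O)c(Oc3cc(O)c(Oc4cc(O)c(O)c(O)c4Oc4cc(O)c(Oc5cc(O)c(Oc6cc(O)c(O)c(O)c6)c(O)c5)c(O)c4)c(O)c3)c(O)c2)c(O)c1 | target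

**Step count and risks**

Total step count: 20 (18 in the main line, 2 for the ring D building block 20).
Longest linear sequence: 18 steps (steps 1–9 and 12–20, from syringaldehyde).

Steps most likely to fail:

1. Step 5. Oxygen acylation through the enolate oxygen on carbon 5 (closure of a pyranone) or retro-Claisen loss of the acetyl group may outrun the slow carbon acylation by the weakly acidic methyl terminus, and the hot basic medium may degrade the phloroglucinolate before quenching. The fallback gives up building ring A and brings it in fully oxygenated. It sets out from 13 and returns to the route at 12. Commercial 2,4,6-trimethoxybenzaldehyde is oxidised with mCPBA in CH2Cl2 to 2,4,6-trimethoxyphenyl formate F1, which acidic methanol cleaves in the same flask to 2,4,6-trimethoxyphenol F2. The phenoxide of F2 (K2CO3, DMF, 120 °C) displaces fluoride from 13 to give 2,6-dimethoxy-4-(2,4,6-trimethoxyphenoxy)benzaldehyde F3. Baeyer–Villiger oxidation of F3 with mCPBA gives 2,6-dimethoxy-4-(2,4,6-trimethoxyphenoxy)phenyl formate F4, and methanolysis of F4 delivers 12, from which step 8 continues.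

2. Step 20. Cleavage may stop short when partly demethylated boron phenoxides precipitate from CH2Cl2, and the free polyphenol (pentaoxygenated ring D, pyrogallol ring G) may oxidise in air during isolation. The fallback sets out from 32 and returns at 33. The ethers are cleaved in solution by the hard acid–soft nucleophile pair AlBr3/EtSH at 0 °C to rt. The crude polyphenol is not isolated but treated directly with Ac2O/pyridine, which gives the heptadecaacetate of the target F5, a stable compound that can be purified on silica. Acid-catalysed methanolysis of F5 (HCl generated from a little AcCl in MeOH, rt, argon) then releases 33 with only volatile by-products.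

3. Step 4. The carboxylation may stall through incomplete second deprotonation, proton transfer from the more acidic product to unreacted dianion, or oxygen acylation, and 6 may lose an acetyl group under base. The fallback reaches the same keto ester by adding the acetyl group last. It sets out from 4 and returns at 8, and so also bypasses step 3. The sodium phenoxide of 4 is alkylated with methyl 4-chloroacetoacetate (NaH, 2 equiv, THF, 0 °C to rt) to give methyl 4-[4-(benzyloxy)-3,5-dimethoxyphenoxy]-3-oxobutanoate F6. Its dianion (NaH, then n-BuLi, THF, 0 °C) is acylated at carbon 4 of the butanoate chain with N-methoxy-N-methylacetamide; the tetrahedral adduct persists until work-up and so cannot quench the dianion, and aqueous NH4Cl then gives 8.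

**Further compounds**

F1 | step 5 | 2,4,6-trimethoxyphenyl formate | COc1cc(OC)c(OC=O)c(OC)c1
F2 | step 5 | 2,4,6-trimethoxyphenol | COc1cc(OC)c(O)c(OC)c1
F3 | step 5 | 2,6-dimethoxy-4-(2,4,6-trimethoxyphenoxy)benzaldehyde | COc1cc(OC)c(Oc2cc(OC)c(C=O)c(OC)c2)c(OC)c1
F4 | step 5 | 2,6-dimethoxy-4-(2,4,6-trimethoxyphenoxy)phenyl formate | COc1cc(OC)c(Oc2cc(OC)c(OC=O)c(OC)c2)c(OC)c1
F5 | step 20 | heptadecaacetate of 33 (every hydroxyl of the target as its acetate) | CC(=O)Oc1cc(OC(C)=O)c(Oc2cc(OC(C)=O)c(Oc3cc(OC(C)=O)c(Oc4cc(OC(C)=O)c(OC(C)=O)c(OC(C)=O)c4Oc4cc(OC(C)=O)c(Oc5cc(OC(C)=O)c(Oc6cc(OC(C)=O)c(OC(C)=O)c(OC(C)=O)c6)c(OC(C)=O)c5)c(OC(C)=O)c4)c(OC(C)=O)c3)c(OC(C)=O)c2)c(OC(C)=O)c1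
F6 | step 4 | methyl 4-[4-(benzyloxy)-3,5-dimethoxyphenoxy]-3-oxobutanoate | COC(=O)CC(=O)COc1cc(OC)c(OCc2ccccc2)c(OC)c1
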